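**Plan**

- Cuts, in retrosynthetic order: the C8 ester to an acrylate plus formaldehyde; then, together, the lactone O–C6 bond and the two exocyclic methylenes (C4=C3, C11=C13), which leads back to a malonic acid on C7, two formaldehyde units and a β-cyclopropane C4–C5–C6 carrying the C15 aldehyde; then C10–CH=CH2 (Wittig), C7–C11 (Negishi), C4–C5/C4–C6 (tethered ylide cyclopropanation) and the cyclohexenone (Diels–Alder).
- Forward: Diels–Alder builds the carbocycle; a bromoacetate on O14 closes the cyclopropane through a temporary δ-lactone; coupling and hydroboration give the C7 side chain and C8–OH; the vinyl group follows; the tether is opened to C14–OAc and the C15 aldehyde; one cascade closes the γ-lactone and installs both methylenes; the C8 acrylate is hydroxymethylated last.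
- Stereochemistry: C10 from the catalyst-controlled Diels–Alder reaction; C5 (cyclopropane face) from the O14 tether; C7 and C8 from one syn hydroboration anti to the cyclopropane; C6 from stereospecific anti opening of the cyclopropane by the C12 carboxylate.
- Enabling feature: on the cyclohexane ring C5–C10, C4 on C5 (β) and the lactone oxygen on C6 (α) are trans-vicinal and C4 is the α-carbon of the C15 aldehyde. This is the pattern left when a carboxylate opens an aldehyde-activated cyclopropane C4–C5–C6 at C6. C3, C13 and the CH2OH carbon of the C8 ester all lie α to a carbonyl group and are traced to formaldehyde.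

Key step: step 16

Remark: locants are those of the elemane skeleton (ring C5–C10; vinyl C1=C2 on C10; C3=C4–C15 on C5; C11(=C13)–C12 on C7; C14 = CH2O on C10); β is the ring face that carries C14.
Remark: the enantiomer of the TADDOL catalyst in step 3 is assumed to be the one that leads to the (R)-enone 7.

**Step 1**
Reactants: 1 2-methylenepropane-1,3-diol
Product: 2 2-{[(4-methoxybenzyl)oxy]methyl}prop-2-en-1-ol
Conditions: NaH (1.0 equiv), 4-methoxybenzyl chloride (1.0 equiv), n-Bu4NI (cat.), THF–DMF, 0 °C → rt, diol in excess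
Reagents that add atoms: 4-methoxybenzyl chloride, COc1ccc(CCl)cc1
Why: Williamson etherification of the symmetric diol used in excess should give the mono-ether; no stereocentre is formed.

**Step 2**
Reactants: 2 2-{[(4-methoxybenzyl)oxy]methyl}prop-2-en-1-ol
Product: 3 2-{[(4-methoxybenzyl)oxy]methyl}acrylaldehyde
Conditions: MnO2 (10 equiv), CH2Cl2, rt
Reagents that add atoms: none
Why: allylic alcohol oxidation with MnO2 stops at the enal and leaves the benzylic ether alone.

**Step 3**
Reactants: 3 2-{[(4-methoxybenzyl)oxy]methyl}acrylaldehyde; 4 (E)-1-(dimethylamino)-3-(tert-butyldimethylsilyloxy)buta-1,3-diene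
Product: 7 (R)-4-(hydroxymethyl)-4-{[(4-methoxybenzyl)oxy]methyl}cyclohex-2-en-1-one, via cycloadduct 5 (not isolated), via amino alcohol 6 (not isolated)
Conditions: 1-naphthyl-TADDOL (20 mol %), toluene, −80 °C; then LiAlH4, Et2O, −78 → 0 °C; then aq. HF, MeCN, 0 °C
Reagents that add atoms: none
Why: hydrogen-bond-catalysed Diels–Alder reaction in which the amino-bearing diene terminus bonds to the enal α-carbon and the chiral diol shields one face of the bound enal, so the quaternary carbon (future C10) is set by the catalyst, after which LiAlH4 reduction of the formyl group and acid-induced desilylation with β-elimination of dimethylamine unveil the enone.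

**Step 4**
Reactants: 7 (R)-4-(hydroxymethyl)-4-{[(4-methoxybenzyl)oxy]methyl}cyclohex-2-en-1-one
Product: 8 (S)-(1-{[(4-methoxybenzyl)oxy]methyl}-4-oxocyclohex-2-en-1-yl)methyl 2-bromoacetate
Conditions: BrCH2COBr, pyridine, CH2Cl2, −20 → 0 °C
Reagents that add atoms: bromoacetyl bromide, BrCC(Br)=O
Why: O-acylation of the neopentylic primary alcohol installs the two-carbon tether (future C4 and C15) on the arm that becomes C14; no stereocentre is touched.

**Step 5**
Reactants: 8 (S)-(1-{[(4-methoxybenzyl)oxy]methyl}-4-oxocyclohex-2-en-1-yl)methyl 2-bromoacetate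
Product: 10 cyclopropane keto-lactone (7-oxo; β-cyclopropane C4–C5–C6; δ-lactone C15(=O)–O14; 10α-CH2OPMB), via ammonium salt 9 (not isolated)
Conditions: DABCO (1.2 equiv), MeCN, rt; then Cs2CO3, 60 °C
Reagents that add atoms: none
Why: Michael-initiated ring closure through an ammonium ylide (ylide cyclopropanation of an enone), in which the tethered ylide carbon must add to C5 on the β face through a six-membered ring and the C6 enolate then displaces DABCO, so C4, C5 and C6 are set with the cyclopropane cis to C14.

**Step 6**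
Reactants: 10 cyclopropane keto-lactone
Product: 11 C7 enol triflate of 10 (C7=C8)
Conditions: KN(SiMe3)2 (1.1 equiv), THF, −78 °C; then PhNTf2
Reagents that add atoms: N-phenylbis(trifluoromethanesulfonimide), O=S(=O)(N(c1ccccc1)S(=O)(=O)C(F)(F)F)C(F)(F)F
Why: kinetic enolate O-triflation, regioselective because the other α-carbon (C6) is a cyclopropane carbon that cannot be enolised.

**Step 7**
Reactants: 11 C7 enol triflate
Product: 12 tert-butyl ester (C7=C8; C7–CH2CO2tBu)
Conditions: BrZnCH2CO2tBu (2 equiv, from tert-butyl bromoacetate and Zn), Pd(PPh3)4 (5 mol %), THF, 60 °C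
Reagents that add atoms: (2-tert-butoxy-2-oxoethyl)zinc bromide, CC(C)(C)OC(=O)C[Zn]Br
Why: Negishi-type cross-coupling of an alkenyl triflate with a Reformatsky zinc enolate forms C7–C11 without touching the lactone or the cyclopropane.

**Step 8**
Reactants: 12 tert-butyl ester
Product: 13 8α-alcohol (7αH; C7 β-CH2CO2tBu)
Conditions: BH3·THF (1.5 equiv), THF, 0 °C; then 30 % H2O2, aq. NaOAc, 0 °C → rt
Reagents that add atoms: hydrogen peroxide, OO
Why: hydroboration–oxidation puts boron on the less substituted C8 and hydrogen on C7, syn and from the α face (anti to the β-cyclopropane on C6 and to the pseudo-axial C10–C14 bond), which sets C7 (side chain β) and C8 (OH α) in one event.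

**Step 9**
Reactants: 13 8α-alcohol
Product: 14 8α-O-Boc di-tert-butyl malonate (C7 β-CH(CO2tBu)2)
Conditions: LiN(SiMe3)2 (3.3 equiv), THF, −78 °C; then Boc2O (2.4 equiv), −78 → −20 °C
Reagents that add atoms: di-tert-butyl dicarbonate, CC(C)(C)OC(=O)OC(=O)OC(C)(C)C
Why: Claisen-type C-acylation of the ester enolate turns the side chain into a di-tert-butyl malonate while the C8 alkoxide is capped as its tert-butyl carbonate; C11 carries two identical esters and is no stereocentre.

**Step 10**
Reactants: 14 8α-O-Boc di-tert-butyl malonate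
Product: 15 primary alcohol (C10 α-CH2OH)
Conditions: DDQ (1.3 equiv), CH2Cl2–pH 7 buffer, 0 °C → rt
Reagents that add atoms: none
Why: oxidative cleavage of the 4-methoxybenzyl ether by DDQ, which spares esters, carbonate, lactone and cyclopropane.

**Step 11**
Reactants: 15 primary alcohol
Product: 16 aldehyde (C10 α-CHO)
Conditions: Dess–Martin periodinane (1.3 equiv), NaHCO3, CH2Cl2, 0 °C → rt
Reagents that add atoms: none
Why: Dess–Martin oxidation of the neopentylic alcohol gives a non-enolisable aldehyde.

**Step 12**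
Reactants: 16 aldehyde
Product: 17 10α-vinyl lactone
Conditions: Ph3PCH3Br (2.6 equiv), KN(SiMe3)2 (2.5 equiv), THF, 0 °C; then 16, −78 → 0 °C
Reagents that add atoms: methylenetriphenylphosphorane (from methyltriphenylphosphonium bromide), C=P(c1ccccc1)(c1ccccc1)c1ccccc1
Why: Wittig methylenation, run with excess ylide because the malonate C–H consumes one equivalent, while the hindered esters, carbonate and lactone should survive at low temperature.

**Step 13**
Reactants: 17 10α-vinyl lactone
Product: 19 14-acetoxy N-methoxy-N-methylamide (δ-lactone opened; C15 amide on the cyclopropane), via hydroxy amide 18 (not isolated)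
Conditions: MeNH(OMe)·HCl (3 equiv), Me3Al (3 equiv), CH2Cl2, 0 °C → rt; then pyridine, Ac2O, DMAP (cat.), 0 °C
Reagents that add atoms: N,O-dimethylhydroxylamine hydrochloride, CNOC.Cl; acetic anhydride, CC(=O)OC(C)=O
Why: aminolysis of the strained δ-lactone by the aluminium amide gives the N-methoxy-N-methylamide and frees the C14 alkoxide, which is acetylated in the same flask before it can relactonise.

**Step 14**
Reactants: 19 14-acetoxy N-methoxy-N-methylamide
Product: 20 cyclopropanecarbaldehyde (C15 aldehyde on the β-cyclopropane)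
Conditions: Cp2Zr(H)Cl (1.5 equiv), THF, 0 °C → rt, 20 min
Reagents that add atoms: none
Why: reduction of the N-methoxy-N-methylamide with Cp2Zr(H)Cl stops at the aldehyde through a stable zirconated hemiaminal and should be faster than attack on esters, carbonate or the hindered neopentylic vinyl group.

**Step 15**
Reactants: 20 cyclopropanecarbaldehyde
Product: 21 8α-hydroxy malonic acid aldehyde (C7 β-CH(CO2H)2)
Conditions: TMSOTf (6 equiv), 2,6-lutidine (8 equiv), CH2Cl2, 0 °C; then pH 5 buffer
Reagents that add atoms: none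
Why: silyl triflate-mediated dealkylation of the tert-butyl esters and carbonate (loss of isobutene, silyl esters hydrolysed on work-up) frees the malonic acid and the C8 alcohol without protic acid, so the acetate survives and no lactone forms onto O8.

**Step 16**
Reactants: 21 8α-hydroxy malonic acid aldehyde
Product: 23 14-acetoxy-8α-hydroxy-15-oxoelema-1,3,11(13)-trien-12,6α-olide, via acrylic acid 22 (not isolated)
Conditions: 37 % aq. CH2O (10 equiv), pyrrolidine (0.5 equiv), EtCO2H (0.5 equiv), i-PrOH–H2O, 23 °C then 50 °C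
Reagents that add atoms: formaldehyde, C=O
Why: Proposed new method: pyrrolidine condenses with the C15 aldehyde to a cyclopropyl iminium ion whose π* orbital weakens the C4–C6 bond, while formaldehyde and the amine convert the malonic acid into acrylic acid 22 (decarboxylative Mannich methylenation); the C12 carboxylate then attacks C6 from the α face, anti to the breaking C4–C6 bond, and the enamine released is intercepted by the formaldehyde iminium ion and eliminates the amine to give the C4=C3 methylene aldehyde. The closest known reaction types are the iminium-ion-catalysed ring opening of formylcyclopropanes by carboxylic acids (homoconjugate addition), the amine-catalysed α-methylenation of aldehydes with formaldehyde and the decarboxylative Mannich methylenation of monosubstituted malonic acids. The γ-lactone is the only ring closed, by 5-exo-tet attack of oxygen on C6 with opening of the three-membered ring, through a boat-like conformer of the carbocycle that the eclipsed cyclopropane bond C5–C6 makes accessible. C6 is the only new stereocentre and is fixed by the stereospecific inversion (O α because C4 was β), which leaves C4 on C5 trans to the new C–O bond; C5, C7, C8 and C10 are untouched. The step needs attack at C6 and not at C5 (only C6 is within reach of the carboxylate on C7), trapping of the malonate carbon and of the enamine by formaldehyde and not by the internal aldehyde or the new α-methylene lactone (secured by an excess of the far more electrophilic formaldehyde iminium ion), and reversible amine addition to the product acceptors (secured by using the amine as its carboxylate salt).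

**Step 17**
Reactants: 23 14-acetoxy-8α-hydroxy-15-oxoelema-1,3,11(13)-trien-12,6α-olide
Product: 24 8α-acrylate of 23
Conditions: acryloyl chloride (1.5 equiv), i-Pr2NEt (2 equiv), CH2Cl2, −40 → −10 °C
Reagents that add atoms: acryloyl chloride, C=CC(Cl)=O
Why: O-acylation of the secondary C8 alcohol at low temperature, with retention at C8.

**Step 18**
Reactants: 24 8α-acrylate
Product: 25 CNP0185525.1 (14-acetoxy-8α-[2-(hydroxymethyl)acryloyloxy]-15-oxoelema-1,3,11(13)-trien-12,6α-olide)
Conditions: 37 % aq. CH2O (5 equiv), DABCO (1.0 equiv), 1,4-dioxane–H2O (1:1), rt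
Reagents that add atoms: formaldehyde, C=O
Why: Morita–Baylis–Hillman hydroxymethylation, in which only the unsubstituted acrylate can form the zwitterionic enolate that captures formaldehyde and then releases DABCO, while the α-substituted acceptors (enal, α-methylene lactone) add the amine only reversibly.

**Compound list**

1 | 2-methylenepropane-1,3-diol | C=C(CO)CO | starting material
2 | 2-{[(4-methoxybenzyl)oxy]methyl}prop-2-en-1-ol | C=C(CO)COCc1ccc(OC)cc1 | intermediate
3 | 2-{[(4-methoxybenzyl)oxy]methyl}acrylaldehyde | C=C(C=O)COCc1ccc(OC)cc1 | intermediate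
4 | (E)-1-(dimethylamino)-3-(tert-butyldimethylsilyloxy)buta-1,3-diene | CN(C)/C=C/C(=C)O[Si](C)(C)C(C)(C)C | starting material
5 | cycloadduct: 2-(dimethylamino)-1-{[(4-methoxybenzyl)oxy]methyl}-4-(tert-butyldimethylsilyloxy)cyclohex-3-ene-1-carbaldehyde, NMe2 cis to CHO | COc1ccc(COC[C@]2(C=O)CCC(O[Si](C)(C)C(C)(C)C)=C[C@H]2N(C)C)cc1 | intermediate (not isolated)
6 | amino alcohol: the CH2OH analogue of 5 | COc1ccc(COC[C@]2(CO)CCC(O[Si](C)(C)C(C)(C)C)=C[C@H]2N(C)C)cc1 | intermediate (not isolated)
7 | (R)-4-(hydroxymethyl)-4-{[(4-methoxybenzyl)oxy]methyl}cyclohex-2-en-1-one | COc1ccc(COC[C@]2(CO)CCC(=O)C=C2)cc1 | intermediate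
8 | (S)-(1-{[(4-methoxybenzyl)oxy]methyl}-4-oxocyclohex-2-en-1-yl)methyl 2-bromoacetate | COc1ccc(COC[C@]2(COC(=O)CBr)CCC(=O)C=C2)cc1 | intermediate
9 | ammonium salt: DABCO-quaternised acetate of 8, bromide | [Br-].COc1ccc(COC[C@]2(COC(=O)C[N+]34CCN(CC3)CC4)CCC(=O)C=C2)cc1 | intermediate (not isolated)
10 | cyclopropane keto-lactone (7-oxo; β-cyclopropane C4–C5–C6; δ-lactone C15(=O)–O14; 10α-CH2OPMB) | COc1ccc(COC[C@]23CCC(=O)[C@H]4[C@H]([C@@H]24)C(=O)OC3)cc1 | intermediate
11 | C7 enol triflate of 10 (C7=C8) | COc1ccc(COC[C@]23CC=C(OS(=O)(=O)C(F)(F)F)[C@H]4[C@H]([C@@H]24)C(=O)OC3)cc1 | intermediate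
12 | tert-butyl ester (C7=C8; C7–CH2CO2tBu) | COc1ccc(COC[C@]23CC=C(CC(=O)OC(C)(C)C)[C@H]4[C@H]([C@@H]24)C(=O)OC3)cc1 | intermediate
13 | 8α-alcohol (7αH; C7 β-CH2CO2tBu) | COc1ccc(COC[C@]23C[C@H](O)[C@@H](CC(=O)OC(C)(C)C)[C@H]4[C@H]([C@@H]24)C(=O)OC3)cc1 | intermediate
14 | 8α-O-Boc di-tert-butyl malonate | COc1ccc(COC[C@]23C[C@H](OC(=O)OC(C)(C)C)[C@@H](C(C(=O)OC(C)(C)C)C(=O)OC(C)(C)C)[C@H]4[C@H]([C@@H]24)C(=O)OC3)cc1 | intermediate
15 | primary alcohol (C10 α-CH2OH) | OC[C@]12C[C@H](OC(=O)OC(C)(C)C)[C@@H](C(C(=O)OC(C)(C)C)C(=O)OC(C)(C)C)[C@H]3[C@H]([C@@H]13)C(=O)OC2 | intermediate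
16 | aldehyde (C10 α-CHO) | O=C[C@]12C[C@H](OC(=O)OC(C)(C)C)[C@@H](C(C(=O)OC(C)(C)C)C(=O)OC(C)(C)C)[C@H]3[C@H]([C@@H]13)C(=O)OC2 | intermediate
17 | 10α-vinyl lactone | C=C[C@]12C[C@H](OC(=O)OC(C)(C)C)[C@@H](C(C(=O)OC(C)(C)C)C(=O)OC(C)(C)C)[C@H]3[C@H]([C@@H]13)C(=O)OC2 | intermediate
18 | hydroxy amide: 14-hydroxy C15 N-methoxy-N-methylamide | C=C[C@]1(CO)C[C@H](OC(=O)OC(C)(C)C)[C@@H](C(C(=O)OC(C)(C)C)C(=O)OC(C)(C)C)[C@H]2[C@H]([C@@H]12)C(=O)N(C)OC | intermediate (not isolated)
19 | 14-acetoxy C15 N-methoxy-N-methylamide | C=C[C@]1(COC(C)=O)C[C@H](OC(=O)OC(C)(C)C)[C@@H](C(C(=O)OC(C)(C)C)C(=O)OC(C)(C)C)[C@H]2[C@H]([C@@H]12)C(=O)N(C)OC | intermediate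
20 | cyclopropanecarbaldehyde (C15 aldehyde; 8α-OBoc; di-tert-butyl malonate; 14-OAc) | C=C[C@]1(COC(C)=O)C[C@H](OC(=O)OC(C)(C)C)[C@@H](C(C(=O)OC(C)(C)C)C(=O)OC(C)(C)C)[C@H]2[C@H]([C@@H]12)C=O | intermediate
21 | 8α-hydroxy malonic acid aldehyde | C=C[C@]1(COC(C)=O)C[C@H](O)[C@@H](C(C(=O)O)C(=O)O)[C@H]2[C@H]([C@@H]12)C=O | intermediate
22 | acrylic acid (C7 β-C(=CH2)CO2H; formylcyclopropane intact) | C=C[C@]1(COC(C)=O)C[C@H](O)[C@@H](C(=C)C(=O)O)[C@H]2[C@H]([C@@H]12)C=O | intermediate (not isolated)
23 | 14-acetoxy-8α-hydroxy-15-oxoelema-1,3,11(13)-trien-12,6α-olide | C=C[C@]1(COC(C)=O)C[C@H](O)[C@H]2C(=C)C(=O)O[C@@H]2[C@H]1C(=C)C=O | intermediate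
24 | 8α-acrylate of 23 | C=C[C@]1(COC(C)=O)C[C@H](OC(=O)C=C)[C@H]2C(=C)C(=O)O[C@@H]2[C@H]1C(=C)C=O | intermediate
25 | CNP0185525.1 | C=C[C@]1(COC(C)=O)C[C@H](OC(=O)C(=C)CO)[C@H]2C(=C)C(=O)O[C@@H]2[C@H]1C(=C)C=O | target

**Step count and risks**

Total step count: 18. Longest linear sequence: 18 steps (from 1).

Steps most likely to fail:

1. Step 16 (Proposed new method). The trans ring fusion demands a strained boat-like transition state, so the intramolecular opening may be slow. Condensation between the malonate carbon or the amine and the aldehyde, front-side capture with loss of stereospecificity, or irreversible amine addition could then take over. Fallback with known chemistry, setting out from 20 and returning at 23: 20 is opened intermolecularly with formic acid under diarylprolinol silyl ether iminium catalysis (CHCl3, 40 °C; C5 is neopentylic, so attack should go to C6 with inversion), and aqueous formaldehyde is then added to methylenate the aldehyde, which should give the 6α-formyloxy enal F1. Mild methanolysis (KHCO3, MeOH, 0 °C) should free the 6α-alcohol F2. CF3CO2H in CH2Cl2 should remove the tert-butyl groups and close the 12,6α-lactone by acylation, giving the α-carboxy lactone F3. Decarboxylative Mannich methylenation (Et2NH, aq. CH2O; then NaOAc, AcOH, 70 °C) then gives 23.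

2. Step 8. Facial selectivity of the hydroboration may be poor, or borane may reduce the δ-lactone competitively. Fallback setting out from 12 and returning at 13: epoxidation with mCPBA (NaHCO3, CH2Cl2, 0 °C) from the α face should give the 7α,8α-epoxide F4. DBU-induced β-elimination of the epoxide oxygen by the ester α-carbon should give the (E)-γ-hydroxy enoate F5 with the 8α-hydroxyl in place. Hydroxyl-directed hydrogenation with [Ir(cod)(PCy3)(py)]PF6 and H2 in CH2Cl2 delivers hydrogen to C7 from the α face and should give 13.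

3. Step 18. Turnover on the hindered acrylate may be slow, and amine or water may add to the other acceptors or the acetate may be lost on long exposure to aqueous base. Fallback setting out from 23 and returning at 25: methyl 2-(hydroxymethyl)acrylate is silylated (TBSCl, imidazole, CH2Cl2) to the methyl ester F6 and saponified (LiOH, THF–H2O, 0 °C) to the acid F7. 23 is esterified with F7 (2,4,6-trichlorobenzoyl chloride, Et3N; then DMAP, toluene; Yamaguchi esterification) to the silyl ether F8. HF·pyridine in THF at 0 °C removes the silyl group to give 25.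

**Further compounds**

F1 | step 16 | 6α-formyloxy enal (8α-OBoc; C7 β-CH(CO2tBu)2; C5 β-C(=CH2)CHO; 14-OAc) | C=C[C@]1(COC(C)=O)C[C@H](OC(=O)OC(C)(C)C)[C@@H](C(C(=O)OC(C)(C)C)C(=O)OC(C)(C)C)[C@H](OC=O)[C@H]1C(=C)C=O
F2 | step 16 | 6α-alcohol corresponding to F1 | C=C[C@]1(COC(C)=O)C[C@H](OC(=O)OC(C)(C)C)[C@@H](C(C(=O)OC(C)(C)C)C(=O)OC(C)(C)C)[C@H](O)[C@H]1C(=C)C=O
F3 | step 16 | 11-carboxy-12,6α-lactone with 8α-OH (C11 epimers) | C=C[C@]1(COC(C)=O)C[C@H](O)[C@H]2C(C(O)=O)C(=O)O[C@@H]2[C@H]1C(=C)C=O
F4 | step 8 | 7α,8α-epoxide of 12 | COc1ccc(COC[C@]23C[C@@H]5O[C@]5(CC(=O)OC(C)(C)C)[C@H]4[C@H]([C@@H]24)C(=O)OC3)cc1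
F5 | step 8 | (E)-γ-hydroxy enoate (C7=C11; 8α-OH) | COc1ccc(COC[C@]23C[C@H](O)/C(=C/C(=O)OC(C)(C)C)[C@H]4[C@H]([C@@H]24)C(=O)OC3)cc1
F6 | step 18 | methyl 2-{[(tert-butyldimethylsilyl)oxy]methyl}acrylate | C=C(CO[Si](C)(C)C(C)(C)C)C(=O)OC
F7 | step 18 | 2-{[(tert-butyldimethylsilyl)oxy]methyl}acrylic acid | C=C(CO[Si](C)(C)C(C)(C)C)C(=O)O
F8 | step 18 | tert-butyldimethylsilyl ether of 25 | C=C[C@]1(COC(C)=O)C[C@H](OC(=O)C(=C)CO[Si](C)(C)C(C)(C)C)[C@H]2C(=C)C(=O)O[C@@H]2[C@H]1C(=C)C=O
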